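**Retrosynthetic overview**
- Target ⇐ 12‑nor‑8‑ketone that already carries the aryl ether: C6=C7 dehydrogenation, methyl addition at C8, then oxidative 1,3‑transposition give the 8‑methyl‑7‑en‑6‑one.
- That ketone ⇐ one‑flask carbenoid ring expansion of a trans‑hydrindan‑1‑one (five‑membered pre‑ring B → ring B, C9 inserted next to C10); the regiodefined enolate is trapped by the chloromethyl ether of isofraxidin (C9–C11 bond, C9 stereocentre, fragment union).
- Hydrindanone ⇐ Hajos–Parrish‑type enedione from 2‑methylcyclopentane‑1,3‑dione and ethyl vinyl ketone, then reductive methylation (C4, C5), axial‑selective reduction (C3) and acylation.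
- Chloromethyl ether ⇐ isofraxidin ⇐ resorcinol (formylation, dibromination, methoxylation, Wittig–lactonisation).
- Ring order: ring A (aldol), five‑membered pre‑ring B (present from the start), ring B by ring expansion; the coumarin is built separately.

Convention (assumption): decalin atoms carry drimane labels (C1–C10, C11 = CH2O, C12 = CH3 on C8, C13/C14 = CH3 on C4, C15 = CH3 on C10); β = face of C15, α = opposite face. The target is 3α‑ester, 5α‑H, 9β‑H (C11 α), 10β‑CH3 = (3R,5R,9R,10R).

**Route**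

Step 1
Reactants: 1 2-methylcyclopentane-1,3-dione; 2 pent-1-en-3-one (ethyl vinyl ketone)
Product: 4 (S)-4,7a-dimethyl-2,3,7,7a-tetrahydro-1H-indene-1,5(6H)-dione, via triketone 3 (not isolated)
Conditions: Et3N (cat.), neat, 25 °C; then L-phenylalanine, (+)-camphorsulfonic acid, DMF, 30→70 °C
Reagents that add atoms: none
Why: Michael addition followed by the amino‑acid‑catalysed Hajos–Parrish–Eder–Sauer–Wiechert aldol condensation, in which the L‑phenylalanine enamine desymmetrises the prochiral 1,3‑dione and sets the quaternary centre (future C10) as S, the ee being raised by recrystallisation.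

Step 2
Reactants: 4 (S)-4,7a-dimethyl-2,3,7,7a-tetrahydro-1H-indene-1,5(6H)-dione
Product: 5 (S)-4',7a'-dimethyl-2',3',7',7a'-tetrahydrospiro[[1,3]dioxolane-2,1'-inden]-5'(6'H)-one
Conditions: (Me3SiOCH2)2, Me3SiOTf (cat.), CH2Cl2, –78→–20 °C
Reagents that add atoms: 1,2-bis(trimethylsilyloxy)ethane, C[Si](C)(C)OCCO[Si](C)(C)C
Why: Noyori ketalisation under kinetic control protects the saturated cyclopentanone in preference to the less electrophilic conjugated carbonyl, and the low temperature prevents double‑bond migration.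

Step 3
Reactants: 5 (S)-4',7a'-dimethyl-2',3',7',7a'-tetrahydrospiro[[1,3]dioxolane-2,1'-inden]-5'(6'H)-one
Product: 7 (3a'S,7a'S)-4',4',7a'-trimethylhexahydrospiro[[1,3]dioxolane-2,1'-inden]-5'(4'H)-one, via lithium enolate 6 (not isolated)
Conditions: Li, NH3(l), THF, t-BuOH (1 equiv), –78 °C; then MeI, –78→–33 °C
Reagents that add atoms: iodomethane, CI
Why: Stork reductive alkylation, in which two‑electron reduction of the enone and protonation of the β‑carbon (C5) on the face opposite the angular methyl give the trans ring fusion (5α‑H), and the regiodefined enolate 6 is C‑methylated to build the gem‑dimethyl carbon C4.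

Step 4
Reactants: 7 (3a'S,7a'S)-4',4',7a'-trimethylhexahydrospiro[[1,3]dioxolane-2,1'-inden]-5'(4'H)-one
Product: 9 (3aS,5R,7aS)-5-hydroxy-4,4,7a-trimethyloctahydro-1H-inden-1-one, via hydroxy ketal 8 (not isolated)
Conditions: LiBH(s-Bu)3, THF, –78→0 °C; then 3 M HCl, THF, 25 °C
Reagents that add atoms: water, O
Why: Diastereoselective ketone reduction in which the bulky trialkylborohydride attacks the 4,4‑dimethyl‑3‑ketone along the equatorial trajectory and gives the axial 3α‑alcohol (trans to C15), after which the acidic quench hydrolyses the dioxolane.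

Step 5
Reactants: 9 (3aS,5R,7aS)-5-hydroxy-4,4,7a-trimethyloctahydro-1H-inden-1-one; 10 3-methylbutanoyl chloride
Product: 11 (3aS,5R,7aS)-4,4,7a-trimethyl-1-oxooctahydro-1H-inden-5-yl 3-methylbutanoate
Conditions: DMAP, pyridine, CH2Cl2, 0→40 °C
Reagents that add atoms: none
Why: DMAP‑catalysed acylation through the acylpyridinium ion esterifies the hindered axial alcohol without touching any stereocentre.

Step 6
Reactants: 12 resorcinol
Product: 14 2,4-dihydroxybenzaldehyde, via iminium salt 13 (not isolated)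
Conditions: POCl3, DMF, MeCN, –15→25 °C; then H2O, 50 °C
Reagents that add atoms: N,N-dimethylformamide, CN(C)C=O; water, O
Why: Vilsmeier–Haack formylation attacks the position para to one hydroxyl and ortho to the other, and hydrolysis of the iminium salt releases the aldehyde.

Step 7
Reactants: 14 2,4-dihydroxybenzaldehyde
Product: 15 3,5-dibromo-2,4-dihydroxybenzaldehyde
Conditions: Br2 (2 equiv), AcOH, 25 °C
Reagents that add atoms: bromine, BrBr
Why: Electrophilic aromatic bromination takes the two remaining positions ortho/para to the hydroxyls, the formyl group blocking the third.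

Step 8
Reactants: 15 3,5-dibromo-2,4-dihydroxybenzaldehyde
Product: 16 2,4-dihydroxy-3,5-dimethoxybenzaldehyde
Conditions: NaOMe, CuBr (cat.), DMF/MeOH, 110 °C; then aq HCl
Reagents that add atoms: sodium methoxide, [Na+].[O-]C
Why: Copper‑catalysed Ullmann‑type methoxylation of ortho‑bromophenolates, the reaction that turns bromovanillin into syringaldehyde, replaces both bromides.

Step 9
Reactants: 16 2,4-dihydroxy-3,5-dimethoxybenzaldehyde
Product: 18 isofraxidin (7-hydroxy-6,8-dimethoxy-2H-chromen-2-one), via cinnamate ester 17 (not isolated)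
Conditions: Ph3P=CHCO2Et, N,N-diethylaniline, 210 °C
Reagents that add atoms: ethyl (triphenylphosphoranylidene)acetate, CCOC(=O)C=P(c1ccccc1)(c1ccccc1)c1ccccc1
Why: Wittig olefination of the salicylaldehyde followed by thermal E/Z equilibration and lactonisation of the ortho‑hydroxycinnamate gives the coumarin in one operation.

Step 10
Reactants: 18 isofraxidin
Product: 19 6,8-dimethoxy-7-[(methylthio)methoxy]-2H-chromen-2-one
Conditions: NaH, ClCH2SCH3, NaI (cat.), DMF, 0→25 °C
Reagents that add atoms: chloromethyl methyl sulfide, CSCCl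
Why: Williamson‑type SN2 O‑alkylation of the sodium phenoxide by the activated α‑chloro sulfide gives the methylthiomethyl ether.

Step 11
Reactants: 19 6,8-dimethoxy-7-[(methylthio)methoxy]-2H-chromen-2-one
Product: 20 7-(chloromethoxy)-6,8-dimethoxy-2H-chromen-2-one
Conditions: SO2Cl2, CH2Cl2, –20→0 °C; evaporate, use crude
Reagents that add atoms: sulfuryl chloride, O=S(=O)(Cl)Cl
Why: Chlorinolysis of the O,S‑acetal through the chlorosulfonium ion gives the aryl chloromethyl ether, the sulfide reacting far faster than the electron‑poor coumarin.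

Step 12
Reactants: 11 (3aS,5R,7aS)-4,4,7a-trimethyl-1-oxooctahydro-1H-inden-5-yl 3-methylbutanoate; 20 7-(chloromethoxy)-6,8-dimethoxy-2H-chromen-2-one
Product: 23 7-{[3α-(3-methylbutanoyloxy)-8-oxo-12-nor-5α,9βH-driman-11-yl]oxy}-6,8-dimethoxy-2H-chromen-2-one, via dibromomethyl carbinolate 21 (not isolated), via ring-expanded lithium enolate 22 (not isolated)
Conditions: CH2Br2, lithium 2,2,6,6-tetramethylpiperidide, THF, –95 °C; n-BuLi, –95→–30 °C; then 20, –78→–30 °C
Reagents that add atoms: dibromomethane, BrCBr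
Why: Proposed new method: carbenoid ring expansion with in‑flask aryloxymethylation, in which LiCHBr2 adds to the cyclopentanone from the α face, bromine–lithium exchange gives a β‑oxido carbenoid whose electron‑rich angular C10–C8 bond (anti to the leaving bromide) shifts to the carbenoid carbon with retention at C10 and loss of LiBr, the resulting six‑membered enolate 22 has its double bond fixed at C8=C9, and the oxocarbenium‑like chloromethyl ether 20 alkylates it axially on the face opposite the C15 methyl so that C11 is α and H9 is β; the closest known chemistry is the Taguchi–Yamamoto–Nozaki β‑oxido carbenoid ring enlargement of cycloalkanones and the C‑alkylation of lithium enolates by chloromethyl ethers, neither shown for migration of a ring‑fusion quaternary carbon in an ester‑bearing hydrindanone nor combined to join two fragments.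

Step 13
Reactants: 23 7-{[3α-(3-methylbutanoyloxy)-8-oxo-12-nor-5α,9βH-driman-11-yl]oxy}-6,8-dimethoxy-2H-chromen-2-one
Product: 24 7-{[3α-(3-methylbutanoyloxy)-8-oxo-12-nor-5α,9βH-drim-6-en-11-yl]oxy}-6,8-dimethoxy-2H-chromen-2-one
Conditions: 2-iodoxybenzoic acid (IBX), 4-methoxypyridine N-oxide, DMSO, 25→45 °C
Reagents that add atoms: none
Why: IBX dehydrogenation (Nicolaou) runs through the enol on the C7 side, whose axial hydrogen is stereoelectronically available, whereas the equatorial H9 is not, so the C9 centre and the β‑aryloxy group should survive.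

Step 14
Reactants: 24 7-{[3α-(3-methylbutanoyloxy)-8-oxo-12-nor-5α,9βH-drim-6-en-11-yl]oxy}-6,8-dimethoxy-2H-chromen-2-one
Product: 25 7-{[8-hydroxy-3α-(3-methylbutanoyloxy)-5α,9βH-drim-6-en-11-yl]oxy}-6,8-dimethoxy-2H-chromen-2-one (C8 epimers)
Conditions: MeLi, CeCl3, THF, –78 °C
Reagents that add atoms: methyllithium, [Li]C
Why: The organocerium reagent (Imamoto conditions) adds 1,2 to the enone carbonyl, is too weakly basic to enolise C9 or trigger β‑elimination, and spares the ester and the lactone at –78 °C, while the new carbinol centre is erased in the next step.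

Step 15
Reactants: 25 7-{[8-hydroxy-3α-(3-methylbutanoyloxy)-5α,9βH-drim-6-en-11-yl]oxy}-6,8-dimethoxy-2H-chromen-2-one
Product: 26 7-{[(3R,5R,9R,10R)-3-(3-methylbutanoyloxy)-6-oxodrim-7-en-11-yl]oxy}-6,8-dimethoxy-2H-chromen-2-one (CNP0279705.1)
Conditions: pyridinium chlorochromate (C5H5NH)[CrO3Cl], 4 Å MS, CH2Cl2, 25 °C
Reagents that add atoms: pyridinium chlorochromate, [O-][Cr](=O)(=O)Cl.c1cc[nH+]cc1
Why: Dauben–Babler oxidative 1,3‑transposition, in which the tertiary allylic chromate ester shifts to C6 and is oxidised to the 8‑methyl‑7‑en‑6‑one, C5 keeping the trans (and thermodynamically preferred) fusion and C9 staying untouched.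

**Compound list**
1 | 2-methylcyclopentane-1,3-dione | CC1C(=O)CCC1=O | starting material
2 | pent-1-en-3-one (ethyl vinyl ketone) | CCC(=O)C=C | starting material
3 | 2-methyl-2-(3-oxopentyl)cyclopentane-1,3-dione (triketone) | CCC(=O)CCC1(C)C(=O)CCC1=O | intermediate
4 | (S)-4,7a-dimethyl-2,3,7,7a-tetrahydro-1H-indene-1,5(6H)-dione | O=C1CCC2=C(C)C(=O)CC[C@]12C | intermediate
5 | (S)-4',7a'-dimethyl-2',3',7',7a'-tetrahydrospiro[[1,3]dioxolane-2,1'-inden]-5'(6'H)-one | O1CCOC12CCC3=C(C)C(=O)CC[C@]23C | intermediate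
6 | lithium (3a'S,7a'S)-4',7a'-dimethyl-2',3',3a',6',7',7a'-hexahydrospiro[[1,3]dioxolane-2,1'-inden]-5'-olate (trans-fused enolate) | O1CCOC12CC[C@H]3C(C)=C([O-])CC[C@]23C.[Li+] | intermediate
7 | (3a'S,7a'S)-4',4',7a'-trimethylhexahydrospiro[[1,3]dioxolane-2,1'-inden]-5'(4'H)-one (trans ring fusion) | O1CCOC12CC[C@H]3C(C)(C)C(=O)CC[C@]23C | intermediate
8 | (3a'S,5'R,7a'S)-4',4',7a'-trimethyloctahydrospiro[[1,3]dioxolane-2,1'-inden]-5'-ol (axial OH, trans to the angular methyl) | O1CCOC12CC[C@H]3C(C)(C)[C@H](O)CC[C@]23C | intermediate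
9 | (3aS,5R,7aS)-5-hydroxy-4,4,7a-trimethyloctahydro-1H-inden-1-one | O=C1CC[C@H]2C(C)(C)[C@H](O)CC[C@]12C | intermediate
10 | 3-methylbutanoyl chloride | CC(C)CC(=O)Cl | starting material
11 | (3aS,5R,7aS)-4,4,7a-trimethyl-1-oxooctahydro-1H-inden-5-yl 3-methylbutanoate | O=C1CC[C@H]2C(C)(C)[C@H](OC(=O)CC(C)C)CC[C@]12C | intermediate
12 | resorcinol | Oc1cccc(O)c1 | starting material
13 | (2,4-dihydroxybenzylidene)dimethyliminium chloride | C[N+](C)=Cc1ccc(O)cc1O.[Cl-] | intermediate
14 | 2,4-dihydroxybenzaldehyde | O=Cc1ccc(O)cc1O | intermediate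
15 | 3,5-dibromo-2,4-dihydroxybenzaldehyde | O=Cc1cc(Br)c(O)c(Br)c1O | intermediate
16 | 2,4-dihydroxy-3,5-dimethoxybenzaldehyde | O=Cc1cc(OC)c(O)c(OC)c1O | intermediate
17 | ethyl (Z)-3-(2,4-dihydroxy-3,5-dimethoxyphenyl)acrylate | CCOC(=O)/C=C\c1cc(OC)c(O)c(OC)c1O | intermediate
18 | isofraxidin (7-hydroxy-6,8-dimethoxy-2H-chromen-2-one) | COc1cc2ccc(=O)oc2c(OC)c1O | intermediate
19 | 6,8-dimethoxy-7-[(methylthio)methoxy]-2H-chromen-2-one | COc1cc2ccc(=O)oc2c(OC)c1OCSC | intermediate
20 | 7-(chloromethoxy)-6,8-dimethoxy-2H-chromen-2-one | COc1cc2ccc(=O)oc2c(OC)c1OCCl | intermediate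
21 | lithium alkoxide of the 1α-(dibromomethyl)-1β-hydroxy adduct of 11 (O β, CHBr2 α) | [Li+].[O-][C@@]1(C(Br)Br)CC[C@H]2C(C)(C)[C@H](OC(=O)CC(C)C)CC[C@]12C | intermediate
22 | lithium 8-enolate (C8=C9) of 3α-(3-methylbutanoyloxy)-11,12-dinor-5α-driman-8-one | [Li+].[O-]C1=C[C@@]2(C)CC[C@@H](OC(=O)CC(C)C)C(C)(C)[C@@H]2CC1 | intermediate
23 | 7-{[3α-(3-methylbutanoyloxy)-8-oxo-12-nor-5α,9βH-driman-11-yl]oxy}-6,8-dimethoxy-2H-chromen-2-one (C11 α) | COc1cc2ccc(=O)oc2c(OC)c1OC[C@@H]1C(=O)CC[C@H]2C(C)(C)[C@H](OC(=O)CC(C)C)CC[C@]12C | intermediate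
24 | 7-{[3α-(3-methylbutanoyloxy)-8-oxo-12-nor-5α,9βH-drim-6-en-11-yl]oxy}-6,8-dimethoxy-2H-chromen-2-one | COc1cc2ccc(=O)oc2c(OC)c1OC[C@@H]1C(=O)C=C[C@H]2C(C)(C)[C@H](OC(=O)CC(C)C)CC[C@]12C | intermediate
25 | 7-{[8-hydroxy-3α-(3-methylbutanoyloxy)-5α,9βH-drim-6-en-11-yl]oxy}-6,8-dimethoxy-2H-chromen-2-one (C8 epimers, not specified) | COc1cc2ccc(=O)oc2c(OC)c1OC[C@@H]1C(C)(O)C=C[C@H]2C(C)(C)[C@H](OC(=O)CC(C)C)CC[C@]12C | intermediate
26 | 7-{[(3R,5R,9R,10R)-3-(3-methylbutanoyloxy)-6-oxodrim-7-en-11-yl]oxy}-6,8-dimethoxy-2H-chromen-2-one | COc1cc2ccc(=O)oc2c(OC)c1OC[C@@H]1C(C)=CC(=O)[C@H]2C(C)(C)[C@H](OC(=O)CC(C)C)CC[C@]12C | target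

**Totals**
Total step count: 15. Longest linear sequence: 10 steps (steps 6–11, then 12–15).

**Steps most likely to fail**

Step 12 (proposed new step). The angular carbon may not migrate cleanly, n‑BuLi may touch the ester, or the hindered enolate may O‑alkylate. The fallback uses known chemistry and sets out from 11. Bis(phenylthio)methyllithium is added to the ketone to give the bis(phenylthio)methyl carbinol F1. CuOSO2CF3 with i‑Pr2NEt then triggers the thionium semipinacol ring expansion, in which the more substituted carbon migrates, to give the α‑phenylthio ketone F2. Reductive C–S cleavage with lithium 4,4'‑di‑tert‑butylbiphenylide at –78 °C regenerates the regiodefined enolate 22. Alkylation with an excess of 20 (the thiolate consumes one equivalent) comes back to the route at 23.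

Step 3. Dissolving‑metal reduction of a hydrindenone can give some cis‑fused product, and over‑methylation is possible. The fallback sets out from 5. Conjugate reduction with the copper hydride reagent made from (CH3)3CCu and i‑Bu2AlH in THF/HMPA delivers hydride anti to the angular methyl and gives the trans‑fused 4α‑methyl ketone F3. Thermodynamic enolate methylation at the more substituted carbon (KOt‑Bu, MeI, t‑BuOH) comes back at 7.

Step 13. The β‑aryloxy ketone may epimerise at C9 or eliminate the phenol during dehydrogenation. The fallback sets out from 23 and avoids the enone. Kinetic deprotonation on the C7 side with KN(SiMe3)2 and trapping with N‑(5‑chloro‑2‑pyridyl)triflimide gives the enol triflate F4. Methyl cross‑coupling (Pd(PPh3)4, AlMe3) gives the drim‑7‑ene ether F5. Allylic oxidation at C6 (CrO3, 3,5‑dimethylpyrazole, CH2Cl2, –20 °C) comes back to the route at the target 26.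

**Further compounds**
F1 | step 12 | 1α-[bis(phenylthio)methyl]-1β-hydroxy adduct of 11 | O[C@@]1(C(Sc3ccccc3)Sc3ccccc3)CC[C@H]2C(C)(C)[C@H](OC(=O)CC(C)C)CC[C@]12C
F2 | step 12 | 3α-(3-methylbutanoyloxy)-9-(phenylthio)-11,12-dinor-5α-driman-8-one (C9 epimers) | c1ccccc1SC1C(=O)CC[C@H]2C(C)(C)[C@H](OC(=O)CC(C)C)CC[C@]12C
F3 | step 3 | trans-fused 4'α,7a'-dimethylhexahydrospiro[[1,3]dioxolane-2,1'-inden]-5'(4'H)-one | O1CCOC12CC[C@H]3[C@H](C)C(=O)CC[C@]23C
F4 | step 13 | 7-en-8-yl trifluoromethanesulfonate (enol triflate) of 23 | COc1cc2ccc(=O)oc2c(OC)c1OC[C@@H]1C(OS(=O)(=O)C(F)(F)F)=CC[C@H]2C(C)(C)[C@H](OC(=O)CC(C)C)CC[C@]12C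
F5 | step 13 | 7-{[3α-(3-methylbutanoyloxy)-5α,9βH-drim-7-en-11-yl]oxy}-6,8-dimethoxy-2H-chromen-2-one | COc1cc2ccc(=O)oc2c(OC)c1OC[C@@H]1C(C)=CC[C@H]2C(C)(C)[C@H](OC(=O)CC(C)C)CC[C@]12C
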